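The oxepane (O, C7–C12) is traced back to a tetrahydropyran lacking C9: the C7/C12 trans relation across the ring oxygen, hard to enforce during seven-ring closure, is set by axial vinyl-cuprate addition to a dihydropyranone, and C9 is then inserted between C8 and C10. The precursor is a 6-siloxy-3-oxabicyclo[4.1.0]heptane in which C9 is a cyclopropane methylene spanning C8 and C10, with C7-vinyl and the C12 (S)-silyloxypropyl chain trans. One-electron oxidation with FeCl3 cleaves the C8–C10 bond, enlarging the ring and, after loss of HCl, delivering the C10 ketone and C8=C9 alkene that later give the C9-Cl/C10-OH pair.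

Key step: step 6

Remark: locants C1–C15 follow the carbon chain of the target (C1≡C2, C3=C4, C6–Cl, ring oxygen between C7 and C12, C9–Cl, C10–OH, C13–Br). TBS = tert-butyldimethylsilyl, TBDPS = tert-butyldiphenylsilyl, TIPS = triisopropylsilyl, TMS = trimethylsilyl.
Remark: by ring nomenclature the bicyclic precursor is a 6-siloxy-3-oxabicyclo[4.1.0]heptane substituted at C2 (vinyl, = C7) and C4 (side chain, = C12); C1 is the fusion CH (= C8), C6 the siloxy carbon (= C10) and C7 the cyclopropane CH2 (= C9).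
Assumption: a Prelog-type NADPH-dependent ketoreductase that accepts ketone 15 is taken to be found by screening a commercial enzyme panel.

Step 1
Reactants: 1 methyl (2S)-2-hydroxybutanoate
Product: 2 methyl (2S)-2-(tert-butyldimethylsilyloxy)butanoate
Conditions: TBSCl, imidazole, DMF, rt
Reagents that add atoms: tert-butyldimethylsilyl chloride, CC(C)(C)[Si](C)(C)Cl
Why: Routine O-silylation of a secondary alcohol that leaves the C13 stereocentre untouched and installs the bulky, non-chelating group that later steers Felkin–Anh addition.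

Step 2
Reactants: 2 methyl (2S)-2-(tert-butyldimethylsilyloxy)butanoate
Product: 4 (2S)-2-(tert-butyldimethylsilyloxy)butanal, via aluminium hemiacetal 3 (not isolated)
Conditions: iBu2AlH, CH2Cl2, −78 °C; aq. potassium sodium tartrate
Reagents that add atoms: none
Why: Partial ester reduction stops at the tetrahedral aluminium hemiacetal at −78 °C, which collapses to the aldehyde on work-up without loss of the α-stereocentre when the crude aldehyde is used at once.

Step 3
Reactants: 4 (2S)-2-(tert-butyldimethylsilyloxy)butanal; 5 (E)-1-methoxy-3-(trimethylsilyloxy)buta-1,3-diene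
Product: 7 (2R)-2-[(1S)-1-(tert-butyldimethylsilyloxy)propyl]-2,3-dihydro-4H-pyran-4-one, via Mukaiyama aldol adduct 6 (not isolated)
Conditions: BF3·OEt2, Et2O, −78 °C; then CF3CO2H, CH2Cl2, 0 °C
Reagents that add atoms: none
Why: Lewis acid-promoted hetero-Diels–Alder reaction by the Mukaiyama aldol/cyclisation pathway, in which monodentate BF3 and the bulky α-silyloxy group enforce Felkin–Anh attack and set C12 as R (12,13-anti) before acid closes the ring with loss of methanol.

Step 4
Reactants: 7 (2R)-2-[(1S)-1-(tert-butyldimethylsilyloxy)propyl]-2,3-dihydro-4H-pyran-4-one; 8 vinylmagnesium bromide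
Product: 9 (2R,6S)-6-ethenyl-2-[(1S)-1-(tert-butyldimethylsilyloxy)propyl]-4-(trimethylsilyloxy)-3,6-dihydro-2H-pyran (2,6-trans)
Conditions: CuBr·SMe2 (10 mol %), Me3SiCl, THF, −78 °C; Et3N, cold aq. NaHCO3 work-up
Reagents that add atoms: chlorotrimethylsilane, C[Si](C)(C)Cl
Why: Copper-catalysed conjugate addition with in situ O-silylation, in which the vinyl group enters axially on the half-chair anti to the pseudo-equatorial C12 chain so that C7 is set trans to C12, and the trapping fixes the enol ether at C8=C10.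

Step 5
Reactants: 9 (2R,6S)-6-ethenyl-2-[(1S)-1-(tert-butyldimethylsilyloxy)propyl]-4-(trimethylsilyloxy)-3,6-dihydro-2H-pyran; 10 diiodomethane
Product: 11 (2S,4R)-2-ethenyl-4-[(1S)-1-(tert-butyldimethylsilyloxy)propyl]-6-(trimethylsilyloxy)-3-oxabicyclo[4.1.0]heptane (2,4-trans; cis-fused; cyclopropane CH2 anti to the vinyl group)
Conditions: Et2Zn, CH2I2 (1:2, ca. 1.2 equiv of carbenoid), Et2O/CH2Cl2, 0 °C; pyridine, then aq. NaHCO3; Et3N-deactivated silica
Reagents that add atoms: none
Why: Furukawa-modified Simmons–Smith cyclopropanation is fastest at the electron-rich trisubstituted silyl enol ether rather than the monosubstituted vinyl group, and syn addition gives the cis-fused cyclopropane, expected anti to the axial C7 vinyl group, although either face would serve because both new stereocentres are erased in step 6.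

Step 6
Reactants: 11 (2S,4R)-2-ethenyl-4-[(1S)-1-(tert-butyldimethylsilyloxy)propyl]-6-(trimethylsilyloxy)-3-oxabicyclo[4.1.0]heptane
Product: 13 (2R,7S)-7-ethenyl-2-[(1S)-1-(tert-butyldimethylsilyloxy)propyl]-2,3-dihydrooxepin-4(7H)-one (2,7-trans), via β-chloro ketone 12 (not isolated)
Conditions: FeCl3 (2.5 equiv), pyridine (1 equiv), DMF, 0 °C; then Et3N, CH2Cl2, 0 °C to rt
Reagents that add atoms: none
Why: FeCl3 exchanges the Me3Si group for trivalent iron at the C10 oxygen, inner-sphere electron transfer gives the cyclopropyloxy radical, and β-scission of the ring-fusion C8–C10 bond leaves the C10 ketone and a secondary C8 radical that takes chlorine from a second FeCl3; triethylamine then removes HCl across C8–C9 through the C9 enolate to give the conjugated enone. The closest known reaction type is the Saegusa–Ito FeCl3 ring enlargement of 1-siloxybicyclo[n.1.0]alkanes to 2-cycloalkenones. The seven-membered ring (O, C7–C12) is not made by cyclisation but by one-carbon enlargement of the tetrahydropyran when the shared cyclopropane bond is cut, so no exo or endo ring-closure mode has to be won. No stereocentre is created, since the C8 chloride is transient and C8 and C10 end as sp2 carbons, and C7 and C12 are spectators, so their trans relation from step 4 is carried over unchanged. The selectivity needed is cleavage of the internal C8–C10 bond over the peripheral C9–C10 bond, which is secured by the larger strain release of the bicycle and by formation of a secondary instead of a primary radical; fast chlorine transfer from excess FeCl3 is relied on to intercept the C8 radical before it can engage the neighbouring vinyl group, and the mild amine base avoids β-alkoxy elimination at C12.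

Step 7
Reactants: 13 (2R,7S)-7-ethenyl-2-[(1S)-1-(tert-butyldimethylsilyloxy)propyl]-2,3-dihydrooxepin-4(7H)-one
Product: 15 (2R,7R)-5-chloro-7-ethenyl-2-[(1S)-1-(tert-butyldimethylsilyloxy)propyl]oxepan-4-one (C5 epimers; C5 = C9), via silyl enol ether 14 (not isolated)
Conditions: [(Ph3P)CuH]6 (5 mol %), PhMe2SiH (1.1 equiv), toluene, rt; then N-chlorosuccinimide, THF, 0 °C
Reagents that add atoms: N-chlorosuccinimide, O=C1CCC(=O)N1Cl
Why: Copper hydride-catalysed 1,4-hydrosilylation spares the isolated vinyl group and gives the C9=C10 silyl enol ether regiospecifically, and electrophilic α-chlorination then places chlorine at C9 only, with the C9 configuration (attack anti to the C7 substituent should favour 9S) left to be fixed in step 8.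

Step 8
Reactants: 15 (2R,7R)-5-chloro-7-ethenyl-2-[(1S)-1-(tert-butyldimethylsilyloxy)propyl]oxepan-4-one (C5 epimers)
Product: 16 (2R,4S,5S,7R)-5-chloro-7-ethenyl-2-[(1S)-1-(tert-butyldimethylsilyloxy)propyl]oxepan-4-ol
Conditions: ketoreductase (Prelog-selective, NADPH-dependent), NADP+ (cat.), iPrOH, triethanolamine buffer pH 8.5, DMSO (10 vol %), 30 °C
Reagents that add atoms: none
Why: Enzymatic dynamic reductive kinetic resolution, in which the acidic C9–H between carbonyl and chlorine epimerises in the mildly basic buffer while the enzyme reduces only the 9S ketone from the Re face of C10, so that C9 (S) and C10 (S) are fixed together as the trans chlorohydrin.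

Step 9
Reactants: 16 (2R,4S,5S,7R)-5-chloro-7-ethenyl-2-[(1S)-1-(tert-butyldimethylsilyloxy)propyl]oxepan-4-ol
Product: 17 (2R,4S,5S,7R)-4-(tert-butyldiphenylsilyloxy)-5-chloro-7-ethenyl-2-[(1S)-1-(tert-butyldimethylsilyloxy)propyl]oxepane
Conditions: TBDPSCl, imidazole, DMAP (cat.), DMF, rt to 40 °C
Reagents that add atoms: tert-butyl(chloro)diphenylsilane, CC(C)(C)[Si](Cl)(c1ccccc1)c1ccccc1
Why: O-Silylation under weakly basic conditions that cannot close the trans chlorohydrin to an epoxide, giving an acid-stable, fluoride-labile ether that keeps C10–OH out of both later deoxyhalogenations and allows selective removal of the C13 TBS ether.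

Step 10
Reactants: 17 (2R,4S,5S,7R)-4-(tert-butyldiphenylsilyloxy)-5-chloro-7-ethenyl-2-[(1S)-1-(tert-butyldimethylsilyloxy)propyl]oxepane
Product: 19 (2R,4S,5S,7R)-5-(tert-butyldiphenylsilyloxy)-4-chloro-7-[(1S)-1-(tert-butyldimethylsilyloxy)propyl]oxepane-2-carbaldehyde, via ozonide 18 (not isolated)
Conditions: O3, CH2Cl2, −78 °C; then PPh3, −78 °C to rt
Reagents that add atoms: ozone, [O-][O+]=O
Why: Ozonolysis with reductive work-up cleaves the only alkene in the molecule to the C6 aldehyde under neutral conditions that do not epimerise the adjacent C7 ether stereocentre.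

Step 11
Reactants: 19 (2R,4S,5S,7R)-5-(tert-butyldiphenylsilyloxy)-4-chloro-7-[(1S)-1-(tert-butyldimethylsilyloxy)propyl]oxepane-2-carbaldehyde; 20 (−)-B-allyldiisopinocampheylborane (from (+)-α-pinene)
Product: 22 (1S)-1-[(2R,4S,5S,7R)-5-(tert-butyldiphenylsilyloxy)-4-chloro-7-[(1S)-1-(tert-butyldimethylsilyloxy)propyl]oxepan-2-yl]but-3-en-1-ol, via borinate 21 (not isolated)
Conditions: 20 (1 M in pentane), Et2O, −78 °C; then aq. NaOH, 30% H2O2, 0 °C
Reagents that add atoms: none
Why: Brown asymmetric allylboration through a closed chair transition state, in which the reagent adds to the Si face of the aldehyde in agreement with the Felkin–Anh preference of the α-alkoxy aldehyde (matched case) and gives the 6S alcohol anti to the ring oxygen.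

Step 12
Reactants: 22 (1S)-1-[(2R,4S,5S,7R)-5-(tert-butyldiphenylsilyloxy)-4-chloro-7-[(1S)-1-(tert-butyldimethylsilyloxy)propyl]oxepan-2-yl]but-3-en-1-ol
Product: 23 (2R,4S,5S,7R)-5-(tert-butyldiphenylsilyloxy)-4-chloro-2-[(1R)-1-chlorobut-3-enyl]-7-[(1S)-1-(tert-butyldimethylsilyloxy)propyl]oxepane
Conditions: CCl4, P(C8H17)3, 1-methylcyclohexene, toluene, 80 °C
Reagents that add atoms: tetrachloromethane, ClC(Cl)(Cl)Cl
Why: Appel-type deoxychlorination, in which chloride displaces the alkoxyphosphonium group by SN2 with inversion and turns the 6S alcohol into the 6R chloride while both other oxygens are silylated.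

Step 13
Reactants: 24 ethynyltriisopropylsilane; 25 bromoethene
Product: 26 but-3-en-1-ynyltriisopropylsilane
Conditions: Pd(PPh3)4 (2 mol %), CuI (4 mol %), iPr2NH, THF, 0 °C to rt
Reagents that add atoms: none
Why: Sonogashira coupling of a terminal alkyne with a vinyl bromide gives the silyl-capped vinylacetylene that serves as the enyne donor.

Step 14
Reactants: 23 (2R,4S,5S,7R)-5-(tert-butyldiphenylsilyloxy)-4-chloro-2-[(1R)-1-chlorobut-3-enyl]-7-[(1S)-1-(tert-butyldimethylsilyloxy)propyl]oxepane; 26 but-3-en-1-ynyltriisopropylsilane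
Product: 27 (3Z,6R,7R,9S,10S,12R,13S)-13-(tert-butyldimethylsilyloxy)-10-(tert-butyldiphenylsilyloxy)-6,9-dichloro-7,12-epoxy-1-(triisopropylsilyl)pentadec-3-en-1-yne
Conditions: second-generation Grubbs catalyst RuCl2(=CHPh)(PCy3)(H2IMes) (10 mol %), 26 (5 equiv), benzene, 65 °C
Reagents that add atoms: none
Why: Olefin cross-metathesis of a terminal alkene with a silyl-capped conjugated enyne, a pairing known to favour the Z-enyne kinetically, with loss of ethene and removal of the minor E isomer by chromatography.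

Step 15
Reactants: 27 (3Z,6R,7R,9S,10S,12R,13S)-13-(tert-butyldimethylsilyloxy)-10-(tert-butyldiphenylsilyloxy)-6,9-dichloro-7,12-epoxy-1-(triisopropylsilyl)pentadec-3-en-1-yne
Product: 28 (3Z,6R,7R,9S,10S,12R,13S)-10-(tert-butyldiphenylsilyloxy)-6,9-dichloro-7,12-epoxy-1-(triisopropylsilyl)pentadec-3-en-1-yn-13-ol
Conditions: camphorsulfonic acid (0.2 equiv), MeOH/CH2Cl2 (1:1), 0 °C to rt
Reagents that add atoms: none
Why: Acid-catalysed methanolysis removes the secondary TBS ether far faster than the TBDPS ether or the alkynyl silane and so exposes only the C13 hydroxyl.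

Step 16
Reactants: 28 (3Z,6R,7R,9S,10S,12R,13S)-10-(tert-butyldiphenylsilyloxy)-6,9-dichloro-7,12-epoxy-1-(triisopropylsilyl)pentadec-3-en-1-yn-13-ol
Product: 29 (3Z,6R,7R,9S,10S,12R,13R)-13-bromo-10-(tert-butyldiphenylsilyloxy)-6,9-dichloro-7,12-epoxy-1-(triisopropylsilyl)pentadec-3-en-1-yne
Conditions: CBr4, P(C8H17)3, 1-methylcyclohexene, toluene, 70 °C
Reagents that add atoms: tetrabromomethane, BrC(Br)(Br)Br
Why: Appel-type deoxybromination with SN2 inversion converts the 13S alcohol into the 13R bromide, the secondary chlorides being inert to bromide under these conditions and the alkyne still capped.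

Step 17
Reactants: 29 (3Z,6R,7R,9S,10S,12R,13R)-13-bromo-10-(tert-butyldiphenylsilyloxy)-6,9-dichloro-7,12-epoxy-1-(triisopropylsilyl)pentadec-3-en-1-yne
Product: 30 (3Z,6R,7R,9S,10S,12R,13R)-13-bromo-6,9-dichloro-7,12-epoxypentadec-3-en-1-yn-10-ol (target)
Conditions: Bu4NF, AcOH (1:1), THF, 0 °C to rt
Reagents that add atoms: none
Why: Fluoride-mediated desilylation cleaves the O–Si bond at C10 and the C(sp)–Si bond together, and the acetic acid buffer keeps the C10 oxygen protonated so that it cannot close onto C9 or promote loss of HBr.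

Compound list
1 | methyl (2S)-2-hydroxybutanoate | CC[C@H](O)C(=O)OC | starting material
2 | methyl (2S)-2-(tert-butyldimethylsilyloxy)butanoate | CC[C@H](O[Si](C)(C)C(C)(C)C)C(=O)OC | intermediate
3 | [(2S)-2-(tert-butyldimethylsilyloxy)-1-methoxybutoxy]bis(2-methylpropyl)aluminium (aluminium hemiacetal, C1 epimers) | CC[C@H](O[Si](C)(C)C(C)(C)C)C(OC)O[Al](CC(C)C)CC(C)C | intermediate
4 | (2S)-2-(tert-butyldimethylsilyloxy)butanal | CC[C@H](O[Si](C)(C)C(C)(C)C)C=O | intermediate
5 | (E)-1-methoxy-3-(trimethylsilyloxy)buta-1,3-diene | CO/C=C/C(=C)O[Si](C)(C)C | starting material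
6 | (1E,5R,6S)-6-(tert-butyldimethylsilyloxy)-5-hydroxy-1-methoxyoct-1-en-3-one | CO/C=C/C(=O)C[C@H]([C@@H](O[Si](C)(C)C(C)(C)C)CC)O | intermediate
7 | (2R)-2-[(1S)-1-(tert-butyldimethylsilyloxy)propyl]-2,3-dihydro-4H-pyran-4-one | C1=CC(=O)C[C@H]([C@@H](O[Si](C)(C)C(C)(C)C)CC)O1 | intermediate
8 | vinylmagnesium bromide | C=C[Mg]Br | starting material
9 | (2R,6S)-6-ethenyl-2-[(1S)-1-(tert-butyldimethylsilyloxy)propyl]-4-(trimethylsilyloxy)-3,6-dihydro-2H-pyran (2,6-trans) | C=C[C@H]1C=C(O[Si](C)(C)C)C[C@H]([C@@H](O[Si](C)(C)C(C)(C)C)CC)O1 | intermediate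
10 | diiodomethane | ICI | starting material
11 | (2S,4R)-2-ethenyl-4-[(1S)-1-(tert-butyldimethylsilyloxy)propyl]-6-(trimethylsilyloxy)-3-oxabicyclo[4.1.0]heptane (2,4-trans, cis-fused, cyclopropane CH2 anti to vinyl) | C=C[C@H]1[C@@H]2C[C@]2(O[Si](C)(C)C)C[C@H]([C@@H](O[Si](C)(C)C(C)(C)C)CC)O1 | intermediate
12 | (2R,7S)-6-chloro-7-ethenyl-2-[(1S)-1-(tert-butyldimethylsilyloxy)propyl]oxepan-4-one (C6 epimers; C6 = C8 of the chain) | C=C[C@H]1C(Cl)CC(=O)C[C@H]([C@@H](O[Si](C)(C)C(C)(C)C)CC)O1 | intermediate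
13 | (2R,7S)-7-ethenyl-2-[(1S)-1-(tert-butyldimethylsilyloxy)propyl]-2,3-dihydrooxepin-4(7H)-one (2,7-trans) | C=C[C@H]1C=CC(=O)C[C@H]([C@@H](O[Si](C)(C)C(C)(C)C)CC)O1 | intermediate
14 | (2R,7R)-4-[dimethyl(phenyl)silyloxy]-7-ethenyl-2-[(1S)-1-(tert-butyldimethylsilyloxy)propyl]-2,3,6,7-tetrahydrooxepine | C=C[C@H]1CC=C(O[Si](C)(C)c2ccccc2)C[C@H]([C@@H](O[Si](C)(C)C(C)(C)C)CC)O1 | intermediate
15 | (2R,7R)-5-chloro-7-ethenyl-2-[(1S)-1-(tert-butyldimethylsilyloxy)propyl]oxepan-4-one (C5 epimers; C5 = C9) | C=C[C@H]1CC(Cl)C(=O)C[C@H]([C@@H](O[Si](C)(C)C(C)(C)C)CC)O1 | intermediate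
16 | (2R,4S,5S,7R)-5-chloro-7-ethenyl-2-[(1S)-1-(tert-butyldimethylsilyloxy)propyl]oxepan-4-ol | C=C[C@H]1C[C@H](Cl)[C@@H](O)C[C@H]([C@@H](O[Si](C)(C)C(C)(C)C)CC)O1 | intermediate
17 | (2R,4S,5S,7R)-4-(tert-butyldiphenylsilyloxy)-5-chloro-7-ethenyl-2-[(1S)-1-(tert-butyldimethylsilyloxy)propyl]oxepane | C=C[C@H]1C[C@H](Cl)[C@@H](O[Si](c2ccccc2)(c2ccccc2)C(C)(C)C)C[C@H]([C@@H](O[Si](C)(C)C(C)(C)C)CC)O1 | intermediate
18 | 3-[(2R,4S,5S,7R)-5-(tert-butyldiphenylsilyloxy)-4-chloro-7-[(1S)-1-(tert-butyldimethylsilyloxy)propyl]oxepan-2-yl]-1,2,4-trioxolane (epimers at the trioxolane carbon) | O1COC(O1)[C@H]2C[C@H](Cl)[C@@H](O[Si](c3ccccc3)(c3ccccc3)C(C)(C)C)C[C@H]([C@@H](O[Si](C)(C)C(C)(C)C)CC)O2 | intermediate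
19 | (2R,4S,5S,7R)-5-(tert-butyldiphenylsilyloxy)-4-chloro-7-[(1S)-1-(tert-butyldimethylsilyloxy)propyl]oxepane-2-carbaldehyde | O=C[C@H]1C[C@H](Cl)[C@@H](O[Si](c2ccccc2)(c2ccccc2)C(C)(C)C)C[C@H]([C@@H](O[Si](C)(C)C(C)(C)C)CC)O1 | intermediate
20 | (−)-B-allyldiisopinocampheylborane | C=CCB([C@@H]1C[C@@H]2C[C@H]([C@H]1C)C2(C)C)[C@@H]1C[C@@H]2C[C@H]([C@H]1C)C2(C)C | starting material
21 | diisopinocampheylborinate ester of alcohol 22 | C=CC[C@H](OB([C@@H]1C[C@@H]2C[C@H]([C@H]1C)C2(C)C)[C@@H]1C[C@@H]2C[C@H]([C@H]1C)C2(C)C)[C@H]1C[C@H](Cl)[C@@H](O[Si](c2ccccc2)(c2ccccc2)C(C)(C)C)C[C@H]([C@@H](O[Si](C)(C)C(C)(C)C)CC)O1 | intermediate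
22 | (1S)-1-[(2R,4S,5S,7R)-5-(tert-butyldiphenylsilyloxy)-4-chloro-7-[(1S)-1-(tert-butyldimethylsilyloxy)propyl]oxepan-2-yl]but-3-en-1-ol | C=CC[C@H](O)[C@H]1C[C@H](Cl)[C@@H](O[Si](c2ccccc2)(c2ccccc2)C(C)(C)C)C[C@H]([C@@H](O[Si](C)(C)C(C)(C)C)CC)O1 | intermediate
23 | (2R,4S,5S,7R)-5-(tert-butyldiphenylsilyloxy)-4-chloro-2-[(1R)-1-chlorobut-3-enyl]-7-[(1S)-1-(tert-butyldimethylsilyloxy)propyl]oxepane | C=CC[C@@H](Cl)[C@H]1C[C@H](Cl)[C@@H](O[Si](c2ccccc2)(c2ccccc2)C(C)(C)C)C[C@H]([C@@H](O[Si](C)(C)C(C)(C)C)CC)O1 | intermediate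
24 | ethynyltriisopropylsilane | C#C[Si](C(C)C)(C(C)C)C(C)C | starting material
25 | bromoethene | C=CBr | starting material
26 | but-3-en-1-ynyltriisopropylsilane | C=CC#C[Si](C(C)C)(C(C)C)C(C)C | intermediate
27 | (3Z,6R,7R,9S,10S,12R,13S)-13-(tert-butyldimethylsilyloxy)-10-(tert-butyldiphenylsilyloxy)-6,9-dichloro-7,12-epoxy-1-(triisopropylsilyl)pentadec-3-en-1-yne | CC(C)[Si](C(C)C)(C(C)C)C#C/C=C\C[C@@H](Cl)[C@H]1C[C@H](Cl)[C@@H](O[Si](c2ccccc2)(c2ccccc2)C(C)(C)C)C[C@H]([C@@H](O[Si](C)(C)C(C)(C)C)CC)O1 | intermediate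
28 | (3Z,6R,7R,9S,10S,12R,13S)-10-(tert-butyldiphenylsilyloxy)-6,9-dichloro-7,12-epoxy-1-(triisopropylsilyl)pentadec-3-en-1-yn-13-ol | CC(C)[Si](C(C)C)(C(C)C)C#C/C=C\C[C@@H](Cl)[C@H]1C[C@H](Cl)[C@@H](O[Si](c2ccccc2)(c2ccccc2)C(C)(C)C)C[C@H]([C@@H](O)CC)O1 | intermediate
29 | (3Z,6R,7R,9S,10S,12R,13R)-13-bromo-10-(tert-butyldiphenylsilyloxy)-6,9-dichloro-7,12-epoxy-1-(triisopropylsilyl)pentadec-3-en-1-yne | CC(C)[Si](C(C)C)(C(C)C)C#C/C=C\C[C@@H](Cl)[C@H]1C[C@H](Cl)[C@@H](O[Si](c2ccccc2)(c2ccccc2)C(C)(C)C)C[C@H]([C@H](Br)CC)O1 | intermediate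
30 | (3Z,6R,7R,9S,10S,12R,13R)-13-bromo-6,9-dichloro-7,12-epoxypentadec-3-en-1-yn-10-ol | C#C/C=C\C[C@@H](Cl)[C@H]1C[C@H](Cl)[C@@H](O)C[C@H]([C@H](Br)CC)O1 | target

Total step count: 17 (16 in the main line plus one for enyne 26). Longest linear sequence: 16 steps (steps 1–12 and 14–17, from 1).

Steps most likely to fail

Step 6. The cyclopropyloxy radical may open the peripheral C9–C10 bond instead of the fusion bond, the C8 radical may add to the neighbouring vinyl group before chlorine transfer, or acid released from FeCl3 may protodesilylate and open the cyclopropanol to a methyl ketone. The fallback replaces the one-electron fragmentation by a two-electron one and sets out from silyl enol ether 9. Dichlorocarbene (Cl3CCO2Na, DME, 80 °C) adds selectively to the electron-rich enol ether to give the gem-dichlorocyclopropane F1. On continued heating in toluene with Et3N, F1 ionises a chloride, opens the C8–C10 bond in a disrotatory cyclopropyl-to-allyl cation process and loses Me3SiCl, giving the 2-chloro enone F2, which already carries the C9 chlorine. Copper hydride 1,4-hydrosilylation ([(Ph3P)CuH]6, PhMe2SiH) followed by aqueous NH4Cl hydrolysis of the chloro enol ether gives α-chloro ketone 15, where the route is rejoined.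

Step 8. Epimerisation at C9 may be too slow relative to reduction, or no enzyme of the panel may reduce the 9S ketone with the required facial sense, so that conversion stalls or the wrong diastereomer accumulates. The fallback sets out from 15 and uses substrate control followed by inversion. The C9 epimers are separated and the 9R ketone is re-equilibrated with Et3N. The 9S ketone is reduced with LiBH(s-Bu)3 (THF, −78 °C), where hydride attack anti to the C–Cl bond (polar Felkin–Anh) should give the cis chlorohydrin F3. Mitsunobu inversion at C10 (4-nitrobenzoic acid, PPh3, diisopropyl azodicarboxylate, toluene) gives the trans 4-nitrobenzoate F4. The ester is cleaved without base by iBu2AlH (CH2Cl2, −78 °C), returning to chlorohydrin 16.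

Step 14. Cross-metathesis may stall through catalyst sequestration by the conjugated enyne, or Z/E discrimination may be insufficient and the isomers hard to separate. The fallback sets out from 23 and builds the enyne by olefination and coupling. Ozonolysis (O3, CH2Cl2, −78 °C; PPh3) gives the β-chloro aldehyde F5. Stork–Zhao olefination (Ph3P=CHI from [Ph3PCH2I]I and NaN(SiMe3)2, THF/DMPU, −78 °C, where addition should outpace β-elimination of chloride) gives the Z-vinyl iodide F6. Sonogashira coupling with alkyne 24 (Pd(PPh3)4, CuI, iPr2NH) returns to 27.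

Further compounds
F1 | step 6 | (2S,4R)-7,7-dichloro-2-ethenyl-4-[(1S)-1-(tert-butyldimethylsilyloxy)propyl]-6-(trimethylsilyloxy)-3-oxabicyclo[4.1.0]heptane | C=C[C@H]1[C@@H]2C(Cl)(Cl)[C@]2(O[Si](C)(C)C)C[C@H]([C@@H](O[Si](C)(C)C(C)(C)C)CC)O1
F2 | step 6 | (2R,7S)-5-chloro-7-ethenyl-2-[(1S)-1-(tert-butyldimethylsilyloxy)propyl]-2,3-dihydrooxepin-4(7H)-one | C=C[C@H]1C=C(Cl)C(=O)C[C@H]([C@@H](O[Si](C)(C)C(C)(C)C)CC)O1
F3 | step 8 | (2R,4R,5S,7R)-5-chloro-7-ethenyl-2-[(1S)-1-(tert-butyldimethylsilyloxy)propyl]oxepan-4-ol | C=C[C@H]1C[C@H](Cl)[C@H](O)C[C@H]([C@@H](O[Si](C)(C)C(C)(C)C)CC)O1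
F4 | step 8 | (2R,4S,5S,7R)-5-chloro-7-ethenyl-2-[(1S)-1-(tert-butyldimethylsilyloxy)propyl]oxepan-4-yl 4-nitrobenzoate | C=C[C@H]1C[C@H](Cl)[C@@H](OC(=O)c2ccc(cc2)[N+](=O)[O-])C[C@H]([C@@H](O[Si](C)(C)C(C)(C)C)CC)O1
F5 | step 14 | (3R)-3-chloro-3-[(2R,4S,5S,7R)-5-(tert-butyldiphenylsilyloxy)-4-chloro-7-[(1S)-1-(tert-butyldimethylsilyloxy)propyl]oxepan-2-yl]propanal | O=CC[C@@H](Cl)[C@H]1C[C@H](Cl)[C@@H](O[Si](c2ccccc2)(c2ccccc2)C(C)(C)C)C[C@H]([C@@H](O[Si](C)(C)C(C)(C)C)CC)O1
F6 | step 14 | (2R,4S,5S,7R)-5-(tert-butyldiphenylsilyloxy)-4-chloro-2-[(1R,3Z)-1-chloro-4-iodobut-3-enyl]-7-[(1S)-1-(tert-butyldimethylsilyloxy)propyl]oxepane | I/C=C\C[C@@H](Cl)[C@H]1C[C@H](Cl)[C@@H](O[Si](c2ccccc2)(c2ccccc2)C(C)(C)C)C[C@H]([C@@H](O[Si](C)(C)C(C)(C)C)CC)O1
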